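**Retrosynthetic overview**
1. The side-chain oxirane (C10–C11) is made last by Shi epoxidation of the prenyl alkene of bis-angelate 21; both angelates come from diol 18 in one double esterification.
2. C1–OH comes from Davis oxidation of the C2-ketone enolate of 15; the prenyl group from cross-metathesis of the allyl group of 13; the C8–C9 bond and C8 from Brown allylation of enal 10.
3. Enal 10 comes from N-oxide oxidation of allylic chloride 8; the ring oxirane cis to the side chain from Luche reduction (5), OH-directed epoxidation (7) and reoxidation (8).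
4. Chloride 4 comes from ene-type chlorination of (R)-(−)-carvone 1, which supplies the carbocycle, the ring methyl and C6.
5. Ring order: six-membered carbocycle (bought with 1, never opened), then the fused oxirane (step 3), then the side-chain oxirane (step 10).

Assumption: the target is the single isomer drawn, read as (1S,3S,4S,6S,8S,10R) with working locants ring C1 (CH–O-angeloyl), C2 (C=O), C3 (C–CH3), C4 (oxirane CH), C5 (CH2), C6 (CH–side chain) and chain C7(=C14H2), C8 (CH–O-angeloyl), C9, C10, C11; the oxirane at C3–C4 is cis to the C6 side chain and trans to the C1 ester, and both esters are angelates, (Z)-2-methylbut-2-enoates.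

**Route**

Step 1
Reactants: 1 (R)-(−)-carvone; 2 calcium hypochlorite Ca(OCl)2
Product: 4 (5R)-5-(3-chloroprop-1-en-2-yl)-2-methylcyclohex-2-en-1-one, via hypochlorous acid 3 (not isolated)
Conditions: Ca(OCl)2, solid CO2, CH2Cl2/H2O, 0 °C
Reagents that add atoms: calcium hypochlorite Ca(OCl)2, [Ca+2].[O-]Cl.[O-]Cl
Why: Ene-type allylic chlorination by electrophilic HOCl attacks only the electron-rich isopropenyl alkene (the enone alkene is deactivated) with double-bond shift to the 2-substituted allyl chloride, and C6 is carried over untouched from carvone.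

Step 2
Reactants: 4 (5R)-5-(3-chloroprop-1-en-2-yl)-2-methylcyclohex-2-en-1-one
Product: 5 (1R,5R)-5-(3-chloroprop-1-en-2-yl)-2-methylcyclohex-2-en-1-ol
Conditions: NaBH4, CeCl3·7H2O, MeOH, −20 °C
Reagents that add atoms: none
Why: Luche 1,2-reduction delivers hydride axially to the enone carbonyl and gives the equatorial C2 alcohol cis to the C6 side chain (the carvone to cis-carveol sense), while the allylic chloride is inert.

Step 3
Reactants: 5 (1R,5R)-5-(3-chloroprop-1-en-2-yl)-2-methylcyclohex-2-en-1-ol; 6 tert-butyl hydroperoxide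
Product: 7 (1R,2R,4S,6S)-4-(3-chloroprop-1-en-2-yl)-1-methyl-7-oxabicyclo[4.1.0]heptan-2-ol (OH, oxirane O and side chain all cis)
Conditions: VO(acac)2 (3 mol%), t-BuOOH (1.5 equiv), CH2Cl2, 0 °C to rt
Reagents that add atoms: tert-butyl hydroperoxide, CC(C)(C)OO
Why: Hydroxyl-directed VO(acac)2-catalysed epoxidation delivers oxygen to the C3=C4 alkene from the face of the C2 hydroxyl, which sets C3 and C4 with the oxirane cis to the side chain and leaves the chloro-alkene (no allylic OH) alone.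

Step 4
Reactants: 7 (1R,2R,4S,6S)-4-(3-chloroprop-1-en-2-yl)-1-methyl-7-oxabicyclo[4.1.0]heptan-2-ol
Product: 8 (1S,4R,6S)-4-(3-chloroprop-1-en-2-yl)-1-methyl-7-oxabicyclo[4.1.0]heptan-2-one
Conditions: Dess–Martin periodinane, CH2Cl2, 0 °C to rt
Reagents that add atoms: none
Why: Dess–Martin oxidation turns the temporary C2 carbinol into the ketone under near-neutral conditions that leave the oxirane, the allylic chloride and C3, C4 and C6 unchanged.

Step 5
Reactants: 8 (1S,4R,6S)-4-(3-chloroprop-1-en-2-yl)-1-methyl-7-oxabicyclo[4.1.0]heptan-2-one; 9 N-methylmorpholine N-oxide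
Product: 10 (1S,4R,6S)-1-methyl-4-(3-oxoprop-1-en-2-yl)-7-oxabicyclo[4.1.0]heptan-2-one
Conditions: NMO (4 equiv), NaI (10 mol%), 4 Å molecular sieves, MeCN, rt
Reagents that add atoms: N-methylmorpholine N-oxide, C[N+]1([O-])CCOCC1
Why: Ganem-type N-oxide oxidation works by iodide-assisted SN2 displacement of the primary allylic chloride by the N-oxide oxygen and loss of N-methylmorpholine, giving the 2-substituted acrolein without acid or strong base that would harm the epoxy ketone.

Step 6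
Reactants: 10 (1S,4R,6S)-1-methyl-4-(3-oxoprop-1-en-2-yl)-7-oxabicyclo[4.1.0]heptan-2-one; 11 (−)-B-allyldiisopinocampheylborane (from (+)-α-pinene)
Product: 13 (1S,4R,6S)-4-[(3S)-3-hydroxyhexa-1,5-dien-2-yl]-1-methyl-7-oxabicyclo[4.1.0]heptan-2-one, via borinate ester 12 (not isolated)
Conditions: 11 (1.2 equiv, pentane), Et2O, −78 °C; then pH 7 phosphate buffer, MeOH, 30% H2O2, 0 °C
Reagents that add atoms: (−)-B-allyldiisopinocampheylborane, C=CCB([C@@H]1C[C@@H]2C[C@H]([C@H]1C)C2(C)C)[C@@H]1C[C@@H]2C[C@H]([C@H]1C)C2(C)C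
Why: Brown asymmetric allylboration through a closed chair transition state is aldehyde-selective at −78 °C and reagent-controlled, the (+)-α-pinene-derived borane adding to the Si face of the enal to set C8 as S (the same sense as benzaldehyde to the S carbinol).

Step 7
Reactants: 13 (1S,4R,6S)-4-[(3S)-3-hydroxyhexa-1,5-dien-2-yl]-1-methyl-7-oxabicyclo[4.1.0]heptan-2-one; 14 2-methyl-2-butene
Product: 15 (1S,4R,6S)-4-[(3S)-3-hydroxy-6-methylhepta-1,5-dien-2-yl]-1-methyl-7-oxabicyclo[4.1.0]heptan-2-one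
Conditions: second-generation Grubbs catalyst RuCl2(=CHPh)(PCy3)(1,3-dimesitylimidazolidin-2-ylidene) (5 mol%), 2-methyl-2-butene/CH2Cl2, 40 °C
Reagents that add atoms: 2-methyl-2-butene, CC=C(C)C
Why: Olefin cross-metathesis with excess 2-methyl-2-butene converts the monosubstituted allyl terminus into the prenyl group with loss of propene, while the hindered 1,1-disubstituted C7=C14 alkene stays out of the catalytic cycle and no stereocentre is touched.

Step 8
Reactants: 15 (1S,4R,6S)-4-[(3S)-3-hydroxy-6-methylhepta-1,5-dien-2-yl]-1-methyl-7-oxabicyclo[4.1.0]heptan-2-one; 16 2-(phenylsulfonyl)-3-phenyloxaziridine (racemic Davis reagent)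
Product: 18 (1S,3S,4S,6S)-3-hydroxy-4-[(3S)-3-hydroxy-6-methylhepta-1,5-dien-2-yl]-1-methyl-7-oxabicyclo[4.1.0]heptan-2-one, via dipotassium alkoxide enolate 17 (not isolated)
Conditions: KN(SiMe3)2 (2.3 equiv), THF, −78 °C; then 16 (1.3 equiv), −78 °C; AcOH quench
Reagents that add atoms: 2-(phenylsulfonyl)-3-phenyloxaziridine, O=S(=O)(c1ccccc1)N1OC1c1ccccc1
Why: Davis enolate oxidation: two equivalents of base give the C8 alkoxide and the only possible enolate (towards C1, since C3 is quaternary), and the oxaziridine transfers oxygen to C1 from the face opposite both the neighbouring C6 substituent and the oxirane oxygen, giving the trans diequatorial C1 hydroxyl (C1 S).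

Step 9
Reactants: 18 (1S,3S,4S,6S)-3-hydroxy-4-[(3S)-3-hydroxy-6-methylhepta-1,5-dien-2-yl]-1-methyl-7-oxabicyclo[4.1.0]heptan-2-one; 19 angelic acid
Product: 21 (1S,3S,4S,6S)-1-methyl-4-{(3S)-6-methyl-3-[(Z)-2-methylbut-2-enoyloxy]hepta-1,5-dien-2-yl}-2-oxo-7-oxabicyclo[4.1.0]heptan-3-yl (Z)-2-methylbut-2-enoate, via mixed anhydride 20 (not isolated)
Conditions: 19 (5 equiv), 2,4,6-trichlorobenzoyl chloride (5 equiv), Et3N (10 equiv), toluene, rt; then 18, 80 °C
Reagents that add atoms: angelic acid, C/C=C(/C)C(=O)O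
Why: Yamaguchi-type mixed-anhydride esterification acylates both secondary hydroxyls at the less hindered angeloyl carbonyl without a nucleophilic acyl-transfer catalyst, which avoids Z to E isomerisation to the tiglate and touches no stereocentre.

Step 10
Reactants: 21 the bis-angelate of step 9; 22 potassium peroxymonosulfate KHSO5
Product: 23 (1S,3S,4S,6S)-4-{(3S)-4-[(2R)-3,3-dimethyloxiran-2-yl]-3-[(Z)-2-methylbut-2-enoyloxy]but-1-en-2-yl}-1-methyl-2-oxo-7-oxabicyclo[4.1.0]heptan-3-yl (Z)-2-methylbut-2-enoate (CNP0247177.2)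
Conditions: Oxone (2KHSO5·KHSO4·K2SO4), D-fructose-derived Shi ketone C12H18O6 (1,2:4,5-di-O-isopropylidene-β-D-erythro-2,3-hexodiulo-2,6-pyranose, 30 mol%), K2CO3, Bu4NHSO4, MeCN/CH2(OMe)2/aq. Na2B4O7 buffer (pH 10.5), 0 °C
Reagents that add atoms: potassium peroxymonosulfate KHSO5, [K+].[O-]S(=O)(=O)OO
Why: Shi asymmetric epoxidation: the chiral dioxirane reacts fastest with the electron-rich trisubstituted C10=C11 alkene (the conjugated angelate alkenes and the 1,1-disubstituted allylic-ester alkene are much slower) through the spiro transition state, and the D-fructose-derived ketone gives the 10R oxirane.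

**Compound list**
1 | (R)-(−)-carvone, (5R)-2-methyl-5-(prop-1-en-2-yl)cyclohex-2-en-1-one | C=C(C)[C@@H]1CC=C(C)C(=O)C1 | starting material
2 | calcium hypochlorite Ca(OCl)2 | [Ca+2].[O-]Cl.[O-]Cl | starting material
3 | hypochlorous acid | OCl | intermediate
4 | (5R)-5-(3-chloroprop-1-en-2-yl)-2-methylcyclohex-2-en-1-one | C=C(CCl)[C@@H]1CC=C(C)C(=O)C1 | intermediate
5 | (1R,5R)-5-(3-chloroprop-1-en-2-yl)-2-methylcyclohex-2-en-1-ol (OH cis to side chain) | C=C(CCl)[C@@H]1CC=C(C)[C@H](O)C1 | intermediate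
6 | tert-butyl hydroperoxide | CC(C)(C)OO | starting material
7 | (1R,2R,4S,6S)-4-(3-chloroprop-1-en-2-yl)-1-methyl-7-oxabicyclo[4.1.0]heptan-2-ol (all cis) | C=C(CCl)[C@@H]1C[C@@H]2O[C@]2(C)[C@H](O)C1 | intermediate
8 | (1S,4R,6S)-4-(3-chloroprop-1-en-2-yl)-1-methyl-7-oxabicyclo[4.1.0]heptan-2-one (oxirane cis to side chain) | C=C(CCl)[C@@H]1C[C@@H]2O[C@]2(C)C(=O)C1 | intermediate
9 | N-methylmorpholine N-oxide | C[N+]1([O-])CCOCC1 | starting material
10 | (1S,4R,6S)-1-methyl-4-(3-oxoprop-1-en-2-yl)-7-oxabicyclo[4.1.0]heptan-2-one | C=C(C=O)[C@@H]1C[C@@H]2O[C@]2(C)C(=O)C1 | intermediate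
11 | (−)-B-allyldiisopinocampheylborane (isopinocampheyl groups from (+)-α-pinene) | C=CCB([C@@H]1C[C@@H]2C[C@H]([C@H]1C)C2(C)C)[C@@H]1C[C@@H]2C[C@H]([C@H]1C)C2(C)C | starting material
12 | diisopinocampheylborinate ester of 13 (B–O bond at C8) | C=C([C@H](CC=C)OB([C@@H]1C[C@@H]2C[C@H]([C@H]1C)C2(C)C)[C@@H]1C[C@@H]2C[C@H]([C@H]1C)C2(C)C)[C@@H]1C[C@@H]2O[C@]2(C)C(=O)C1 | intermediate
13 | (1S,4R,6S)-4-[(3S)-3-hydroxyhexa-1,5-dien-2-yl]-1-methyl-7-oxabicyclo[4.1.0]heptan-2-one | C=C([C@H](CC=C)O)[C@@H]1C[C@@H]2O[C@]2(C)C(=O)C1 | intermediate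
14 | 2-methyl-2-butene | CC=C(C)C | starting material
15 | (1S,4R,6S)-4-[(3S)-3-hydroxy-6-methylhepta-1,5-dien-2-yl]-1-methyl-7-oxabicyclo[4.1.0]heptan-2-one | C=C([C@H](CC=C(C)C)O)[C@@H]1C[C@@H]2O[C@]2(C)C(=O)C1 | intermediate
16 | 2-(phenylsulfonyl)-3-phenyloxaziridine (Davis reagent, racemic trans) | O=S(=O)(c1ccccc1)N1OC1c1ccccc1 | starting material
17 | dipotassium C8-alkoxide C1=C2 enolate of 15 | C=C([C@H](CC=C(C)C)[O-])[C@@H]1C[C@@H]2O[C@]2(C)C([O-])=C1.[K+].[K+] | intermediate
18 | (1S,3S,4S,6S)-3-hydroxy-4-[(3S)-3-hydroxy-6-methylhepta-1,5-dien-2-yl]-1-methyl-7-oxabicyclo[4.1.0]heptan-2-one | C=C([C@H](CC=C(C)C)O)[C@@H]1C[C@@H]2O[C@]2(C)C(=O)[C@H]1O | intermediate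
19 | angelic acid, (Z)-2-methylbut-2-enoic acid | C/C=C(/C)C(=O)O | starting material
20 | (Z)-2-methylbut-2-enoic 2,4,6-trichlorobenzoic anhydride | C/C=C(/C)C(=O)OC(=O)c1c(Cl)cc(Cl)cc1Cl | intermediate
21 | (1S,3S,4S,6S)-1-methyl-4-{(3S)-6-methyl-3-[(Z)-2-methylbut-2-enoyloxy]hepta-1,5-dien-2-yl}-2-oxo-7-oxabicyclo[4.1.0]heptan-3-yl (Z)-2-methylbut-2-enoate | C=C([C@H](CC=C(C)C)OC(=O)/C(C)=C\C)[C@@H]1C[C@@H]2O[C@]2(C)C(=O)[C@H]1OC(=O)/C(C)=C\C | intermediate
22 | potassium peroxymonosulfate KHSO5 (active component of Oxone) | [K+].[O-]S(=O)(=O)OO | starting material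
23 | CNP0247177.2, (1S,3S,4S,6S)-4-{(3S)-4-[(2R)-3,3-dimethyloxiran-2-yl]-3-[(Z)-2-methylbut-2-enoyloxy]but-1-en-2-yl}-1-methyl-2-oxo-7-oxabicyclo[4.1.0]heptan-3-yl (Z)-2-methylbut-2-enoate | C=C([C@H](C[C@H]1OC1(C)C)OC(=O)/C(C)=C\C)[C@@H]1C[C@@H]2O[C@]2(C)C(=O)[C@H]1OC(=O)/C(C)=C\C | target

**Totals**
Total step count: 10. Longest linear sequence: 10 steps, fully linear from 1.

**Three steps most likely to fail**

Step 5 (chloride to enal). The N-oxide displacement may be slow on the chloride, and the 2-substituted acrolein is sensitive to the amine by-product. The fallback sets out from 8 and comes back at 10. It brings in oxygen by carboxylate substitution and makes the aldehyde by alcohol oxidation: CsOAc in DMF gives the allylic acetate (1S,4R,6S)-4-(3-acetoxyprop-1-en-2-yl)-1-methyl-7-oxabicyclo[4.1.0]heptan-2-one F1; K2CO3 in MeOH at 0 °C gives the primary allylic alcohol (1S,4R,6S)-4-(3-hydroxyprop-1-en-2-yl)-1-methyl-7-oxabicyclo[4.1.0]heptan-2-one F2; MnO2 in CH2Cl2 then gives 10.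

Step 8 (hydroxylation through the dianion). The alkoxide enolate next to an oxirane may give Favorskii-type or addition side reactions. The fallback sets out from 13 and comes back at 18, replacing the metal enolate by a silyl enol ether and moving the metathesis to the end. Me3SiOTf and Et3N (CH2Cl2, −78 to 0 °C) silylate the C8 hydroxyl and the ketone together to give the C8 trimethylsilyl ether trimethylsilyl enol ether of 13 F3. Rubottom oxidation (mCPBA, NaHCO3, CH2Cl2, −20 °C; then citric acid, MeOH) attacks the enol ether anti to the C6 substituent, and is selective because the other alkenes are monosubstituted or deactivated. It gives (1S,3S,4S,6S)-3-hydroxy-4-[(3S)-3-hydroxyhexa-1,5-dien-2-yl]-1-methyl-7-oxabicyclo[4.1.0]heptan-2-one F4. Cross-metathesis of this diol with 14 under the conditions of step 7 gives 18.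

Step 10 (Shi epoxidation at pH 10.5 on the bis-ester α-acyloxy ketone). Ester hydrolysis or enolisation at C1 may compete. The fallback sets out from 15 and comes back at 23, placing the asymmetric epoxidation before any ester or acyloxy ketone exists. Shi epoxidation of 15 under the conditions of step 10 gives (1S,4R,6S)-4-{(3S)-4-[(2R)-3,3-dimethyloxiran-2-yl]-3-hydroxybut-1-en-2-yl}-1-methyl-7-oxabicyclo[4.1.0]heptan-2-one F5. Davis oxidation as in step 8 gives (1S,3S,4S,6S)-4-{(3S)-4-[(2R)-3,3-dimethyloxiran-2-yl]-3-hydroxybut-1-en-2-yl}-3-hydroxy-1-methyl-7-oxabicyclo[4.1.0]heptan-2-one F6. Double angeloylation with preformed 20 and excess Et3N then gives 23; base is kept in excess so the hydroxy oxirane does not cyclise to a tetrahydrofuran.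

**Further compounds**
F1 | step 5 | (1S,4R,6S)-4-(3-acetoxyprop-1-en-2-yl)-1-methyl-7-oxabicyclo[4.1.0]heptan-2-one | C=C(COC(C)=O)[C@@H]1C[C@@H]2O[C@]2(C)C(=O)C1
F2 | step 5 | (1S,4R,6S)-4-(3-hydroxyprop-1-en-2-yl)-1-methyl-7-oxabicyclo[4.1.0]heptan-2-one | C=C(CO)[C@@H]1C[C@@H]2O[C@]2(C)C(=O)C1
F3 | step 8 | C8 trimethylsilyl ether trimethylsilyl enol ether of 13 | C=C([C@H](CC=C)O[Si](C)(C)C)[C@@H]1C[C@@H]2O[C@]2(C)C(O[Si](C)(C)C)=C1
F4 | step 8 | (1S,3S,4S,6S)-3-hydroxy-4-[(3S)-3-hydroxyhexa-1,5-dien-2-yl]-1-methyl-7-oxabicyclo[4.1.0]heptan-2-one | C=C([C@H](CC=C)O)[C@@H]1C[C@@H]2O[C@]2(C)C(=O)[C@H]1O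
F5 | step 10 | (1S,4R,6S)-4-{(3S)-4-[(2R)-3,3-dimethyloxiran-2-yl]-3-hydroxybut-1-en-2-yl}-1-methyl-7-oxabicyclo[4.1.0]heptan-2-one | C=C([C@H](C[C@H]1OC1(C)C)O)[C@@H]1C[C@@H]2O[C@]2(C)C(=O)C1
F6 | step 10 | (1S,3S,4S,6S)-4-{(3S)-4-[(2R)-3,3-dimethyloxiran-2-yl]-3-hydroxybut-1-en-2-yl}-3-hydroxy-1-methyl-7-oxabicyclo[4.1.0]heptan-2-one | C=C([C@H](C[C@H]1OC1(C)C)O)[C@@H]1C[C@@H]2O[C@]2(C)C(=O)[C@H]1O
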